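## Structural features

The target is a single 3,6-dihydro-2H-pyran ring (O1, C2, C3, C4=C5, C6); its only ring unsaturation is the trisubstituted C4=C5 bond. C2 carries a 1-carboxyvinyl group bound through its α-carbon, and C5 carries a homofarnesyl chain, (3E,7E)-4,8,12-trimethyltrideca-3,7,11-trien-1-yl, with two (E)-trisubstituted olefins and a terminal isopropylidene group. C2 (R) is the only stereocentre and has no stereogenic neighbour, so its configuration must come from a catalyst or from the chiral pool. The fragile groups are the 2-(1-alkoxyalkyl)acrylic acid (Michael acceptor, addition–elimination with loss of O1, polymerisation), the ionisable allylic ether positions C2 and C6, and the skipped triene, which is prone to cation–olefin cyclisation. The real difficulty is the chain on C5, next to an unsubstituted C6H2, combined with the isolated stereocentre at C2: a plain 2-alkylbutadiene and an aldehyde would put the chain on C4. The key step exploits O1–C2 as a carbonyl retron and C3–C4=C5–C6 as a diene retron. A temporary oxygen on C6 polarises the diene so that C3 bonds to the carbonyl carbon, and an alkyne on C2 stands in for the acrylic acid.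

## Logic of the disconnections

13 to 12. The acyl C–O bond of the carboxyl group is traced back to the ester oxygen of 12. The free acid is the most polymerisation-prone form and is best released last. The forward step must attack the acyl carbon and not the β-carbon of the acrylate.

12 to 11. The bond between the acrylate α-carbon and the carboxyl carbon is cut, and the C=CH2 unit is retraced to C≡C–H. This replaces a Michael acceptor by a robust two-carbon handle. The forward step must put the carboxyl carbon on the internal alkyne carbon and leave four trisubstituted olefins alone.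

11 to 10. The alkyne C–H is traced back to C–Si. The silyl cap is needed earlier to shield the alkyne. Its removal must not touch C2.

10 to 9. The C6–H bond is exchanged for a C6–O bond. This restores the oxygen that makes the ring a hetero-Diels–Alder retron with the correct polarity. The forward step must deliver hydride to C6, not to C4, of an allylic oxocarbenium ion, and faster than the side-chain olefins can trap that ion.

9 to 7 and 8. C2–C3 and O1–C6 are cut together. This removes the ring and both stereocentres of 9 and leaves the two open-chain components 7 and 8. The forward step needs regiocontrol by the oxygen on the diene terminus, carbonyl-over-alkyne chemoselectivity, catalyst control of the aldehyde face, and a (1E) diene.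

7 to 6. The O–Si bond is cut and a γ-hydrogen is returned, so the diene becomes a conjugated carbonyl compound. Enolisation must occur through the s-trans conformer so that oxygen ends up trans to the vinyl group.

6 to 5. The carbonyl is retraced to its masked form. This lets the aldehyde carbon travel protected through the olefination. The hydrolysis must use acid weak enough for the triene.

5 to 4. The C=C bond between the ethylidene carbon and the chain-bearing carbon is cut. The two-carbon unit is then installed without a crossed aldol between two enolisable aldehydes. The olefination must tolerate an enolisable ketone; its geometry does not matter.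

4 to 1 and 2 (through 3). The bond between the methyl carbon of 1 and C1 of 2 is cut. The extra CH2 of the homofarnesyl chain then comes from 1, the (E,E) geometry is purchased with 2, and no C16 halide has to be made. The forward step needs kinetic enolisation at the methyl group and mono-C-alkylation at the primary allylic carbon.

## Other disconnections considered

Alternative 1: The cut goes through C5–C1' and C3–C4 and leaves the ring open. The diol A1 would be assembled in one pot from homofarnesylmagnesium bromide A2, propargyl alcohol A3 and the (R)-glycidyl ether A4.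
- Forward key step: with a catalytic amount of CuI A5, the magnesium alkoxide of A3 directs an anti-carbomagnesiation that puts the chain of A2 on the internal alkyne carbon. The chelated (Z)-alkenylmagnesium then opens A4 at its CH2 terminus.
- In its favour: three fragments converge in one operation. The C4=C5 geometry follows from anti addition plus chelation. The C2 configuration is bought with A4 and does not depend on a catalyst; on this point it is better than the chosen plan, whose sense of induction must be checked.
- Against it here: A2 is not commercial and would need a separate one-carbon homologation of the farnesyl skeleton. The chelated alkenylmagnesium is a sluggish nucleophile toward epoxides, and excess Grignard reagent is normally consumed. The ring still has to be closed by a selective etherification. The protected hydroxymethyl branch of A1 holds one carbon where three are needed, so deprotection, oxidation to an epimerisable α-alkoxy aldehyde, alkyne homologation and the same carbonylation and hydrolysis would follow.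
- Comparison: on placing the chain at C5 it is the equal of the chosen plan. On mechanism it is simpler and more predictable (polar organometallic steps only), but its key step forms no ring and no stereocentre. On step economy it is estimated to be five or six steps longer.

Alternative 2: The cut is the O1–C2 bond. The racemic carbonate A7 would be cyclised to the methyl ester A6, which is identical with 12.
- Forward key step: a chiral cinchona-type tertiary amine adds to the acrylate CH2 of A7 and the carbonate leaves. The alkoxide of the (Z)-allylic alcohol then attacks C2 of the allylammonium ion in a second SN2' event, closing the ring and releasing the amine. The stereocentre of A7 is erased in the first event, so both enantiomers funnel to one product.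
- In its favour: the acrylate is already in place, so only ester hydrolysis follows; this is better than the chosen plan, which needs four operations after its key step. No cation is generated near the triene, which is also better. No throwaway stereocentre is made.
- Against it here: A7 requires a β,γ-unsaturated aldehyde with a (Z)-trisubstituted olefin, which is prone to conjugation, in a slow amine-catalysed acrylate–aldehyde coupling. The primary and secondary hydroxyl groups must be differentiated. The (Z)-olefin needs its own stereoselective construction. An aliphatic alkoxide closing a six-membered ring is a less secure case for asymmetric induction than the usual nucleophiles of this catalysis.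
- Comparison: on structure it is equal (ring and C2 in one step). On mechanism it moves the regiochemical problem into an earlier olefin synthesis. On step economy it is shorter after the key step and longer before it, so comparable or slightly longer overall.

Alternative 3: The cut is the C5–C6 bond. The methoxymethyl ether A9 would cyclise to the silyl ether A8.
- Forward key step: SnCl4 A10 ionises the acetal of A9 to an O1=C6H2 oxocarbenium ion. The silicon-bearing carbon of the (Z)-vinylsilane attacks it, closing the six-membered ring through a β-silyl cation, and loss of silicon leaves C4=C5.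
- In its favour: the position of the ring olefin is fixed by silicon, equal to the chosen plan on regiocontrol. C6 arrives as an unsubstituted CH2, so no deoxygenation is needed; this is better than the chosen plan.
- Against it here: a strong Lewis acid and an unstabilised oxocarbenium ion meet three nucleophilic trisubstituted olefins. The chosen plan also passes through a cation (step 6), but that one is conjugated and is intercepted by excess hydride donor. The C2 stereocentre of A9 needs a separate asymmetric step. The trisubstituted (Z)-vinylsilane carrying the chain needs its own multistep construction. After ring closure, desilylation and two oxidations are still required to reach the acid.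
- Comparison: on structure the ring is closed but no stereocentre is set. On mechanism it is cationic and less compatible with the triene. On step economy it is clearly longer.

Key step: step 5

Remark on the chemistry: the ring is numbered O1, C2 (alkyne or acrylate), C3, C4=C5 (chain), C6, and "homofarnesyl" means (3E,7E)-4,8,12-trimethyltrideca-3,7,11-trien-1-yl; the cis cycloadduct with (R) at C2 is (2R,6R) because the silyloxy oxygen outranks O1 at C6; (L)CrCl is the chloride complex of trivalent chromium with L, the dianion of (1R,2S)-1-{[3-(adamantan-1-yl)-2-hydroxy-5-methylbenzylidene]amino}-2,3-dihydro-1H-inden-2-ol; its sense of induction is assigned by analogy with simple aldehydes and 1-alkoxydienes and must be confirmed on 9, the mirror-image complex being equally accessible.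

## Route

Step 1
Reactants: 1 1,1-dimethoxypropan-2-one; 2 (2E,6E)-farnesyl bromide
Product: 4 (5E,9E)-1,1-dimethoxy-6,10,14-trimethylpentadeca-5,9,13-trien-2-one, via lithium 3,3-dimethoxyprop-1-en-2-olate 3 (not isolated)
Conditions: LiN(iPr)2 (2.1 equiv), 1 (2.2 equiv), THF, −78 °C; then 2 (1.0 equiv), DMPU, −78 → 0 °C
Reagents that add atoms: none
Why: LiN(iPr)2 removes a methyl hydrogen of 1 under kinetic control (the acetal methine is hindered and its enolate carbon would carry two donor oxygens), and enolate 3 displaces bromide at the primary allylic carbon of 2 (SN2 C-alkylation of a ketone enolate); the excess of 3 over 2 is meant to suppress double alkylation, and the (E) olefins of 2 are not touched.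

Step 2
Reactants: 4 (5E,9E)-1,1-dimethoxy-6,10,14-trimethylpentadeca-5,9,13-trien-2-one
Product: 5 (6E,10E)-3-(dimethoxymethyl)-7,11,15-trimethylhexadeca-2,6,10,14-tetraene (mixture of 2E and 2Z)
Conditions: EtPPh3Br (1.5 equiv), NaN(SiMe3)2 (1.4 equiv), THF, 0 °C; then 4, −78 °C → rt
Reagents that add atoms: ethyltriphenylphosphonium bromide, CC[P+](c1ccccc1)(c1ccccc1)c1ccccc1.[Br-]
Why: The non-stabilised ylide adds to the ketone, which is activated by the two α-alkoxy groups, and the oxaphosphetane collapses to the trisubstituted olefin (Wittig olefination); either geometry is acceptable because it is erased in step 4, and the acetal and triene are inert to the ylide.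

Step 3
Reactants: 5 (6E,10E)-3-(dimethoxymethyl)-7,11,15-trimethylhexadeca-2,6,10,14-tetraene
Product: 6 2-homofarnesylbut-2-enal (mixture of 2E and 2Z)
Conditions: PPTS (10 mol %), acetone/H2O (10:1), rt
Reagents that add atoms: water, O
Why: An allylic dimethyl acetal hydrolyses readily through a conjugated oxocarbenium ion (acetal hydrolysis) under pyridinium catalysis, which is too weak to protonate the trisubstituted olefins.

Step 4
Reactants: 6 2-homofarnesylbut-2-enal
Product: 7 (1E)-1-(tert-butyldimethylsilyloxy)-2-homofarnesylbuta-1,3-diene
Conditions: Et3N (2.0 equiv), TBSOTf (1.2 equiv), Et2O, −78 → 0 °C; NaHCO3 work-up, filtration through Et3N-deactivated silica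
Reagents that add atoms: tert-butyldimethylsilyl trifluoromethanesulfonate, CC(C)(C)[Si](C)(C)OS(=O)(=O)C(F)(F)F
Why: O-Silylation gives a silyloxocarbenium ion from which Et3N removes a γ-hydrogen of the methyl group (soft enolisation to a silyl dienol ether); reaction through the favoured s-trans conformer should place oxygen trans to the new vinyl group, that is (1E), and both geometrical isomers of 6 converge on 7.

Step 5
Reactants: 7 (1E)-1-(tert-butyldimethylsilyloxy)-2-homofarnesylbuta-1,3-diene; 8 3-(trimethylsilyl)propynal
Product: 9 (2R,6R)-6-(tert-butyldimethylsilyloxy)-2-[(trimethylsilyl)ethynyl]-5-homofarnesyl-3,6-dihydro-2H-pyran (2,6-cis)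
Conditions: (L)CrCl (5 mol %), 8 (1.5 equiv), powdered 4 Å MS, TBME (concentrated), 0 °C → rt
Reagents that add atoms: none
Why: The aldehyde oxygen of 8 binds to the Lewis-acidic chromium centre of (L)CrCl, and the s-cis diene 7 adds in a concerted, asynchronous [4+2] cycloaddition in which C2–C3 formation runs ahead of O1–C6 formation. The closest known reaction type is the (Schiff base)CrCl-catalysed enantioselective hetero-Diels–Alder reaction of 1-alkoxy- and 1-silyloxy-dienes with aldehydes, alkynyl aldehydes included. The dihydropyran ring is closed by the cycloaddition itself, both ring bonds being made in one intermolecular event from two separate components. C2 is controlled by the catalyst: the indane and adamantyl walls of the tridentate ligand expose one face of the bound carbonyl, and the (1R,2S) ligand is expected to give (2R). C6 is controlled by the diene geometry and the endo preference: the (1E) silyloxy group sits on the outside of the diene and the alkynyl group is endo, which puts both on the same face (cis, 6R). Regioselectivity against the bias of the 2-alkyl group is needed and is secured by the silyloxy donor, which makes the unsubstituted diene terminus the nucleophilic carbon. Chemoselectivity for C=O over C≡C is secured by carbonyl coordination to chromium and by the trimethylsilyl cap, the side-chain olefins are inert to this mild Lewis acid, and any (1Z) isomer of 7 cannot reach the s-cis geometry and should remain unchanged.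

Step 6
Reactants: 9 (2R,6R)-6-(tert-butyldimethylsilyloxy)-2-[(trimethylsilyl)ethynyl]-5-homofarnesyl-3,6-dihydro-2H-pyran
Product: 10 (2R)-2-[(trimethylsilyl)ethynyl]-5-homofarnesyl-3,6-dihydro-2H-pyran
Conditions: Et3SiH (4 equiv), BF3·OEt2 (1.5 equiv), CH2Cl2, −78 → −40 °C
Reagents that add atoms: none
Why: BF3 ionises the anomeric silyloxy group to the O1=C6 oxocarbenium ion conjugated with C4=C5, and Et3SiH delivers hydride to C6, which carries most of the charge, so the olefin stays at C4=C5 (ionic hydrogenation of a Ferrier-type cation); C2 is not involved, the C6 stereocentre disappears, and low temperature with excess silane is meant to outrun capture of the cation by the side-chain olefins.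

Step 7
Reactants: 10 (2R)-2-[(trimethylsilyl)ethynyl]-5-homofarnesyl-3,6-dihydro-2H-pyran
Product: 11 (2R)-2-ethynyl-5-homofarnesyl-3,6-dihydro-2H-pyran
Conditions: K2CO3 (0.3 equiv), MeOH/THF (2:1), rt
Reagents that add atoms: none
Why: Methoxide attacks silicon and releases the acetylide, which the solvent protonates (protodesilylation of an alkynylsilane); the propargylic C2–H is not acidic enough to epimerise under these conditions.

Step 8
Reactants: 11 (2R)-2-ethynyl-5-homofarnesyl-3,6-dihydro-2H-pyran
Product: 12 methyl 2-[(2R)-5-homofarnesyl-3,6-dihydro-2H-pyran-2-yl]prop-2-enoate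
Conditions: Pd(OAc)2 (2 mol %), 2-PyPPh2 (20 mol %), MsOH (20 mol %), CO (10 bar), MeOH/THF (3:1), 45 °C
Reagents that add atoms: carbon monoxide, [C-]#[O+]; methanol, CO
Why: The cationic palladium hydride formed from Pd(OAc)2, the P,N ligand and acid adds to the terminal alkyne with palladium on the internal carbon, and CO insertion followed by methanolysis (pyridyl nitrogen as proton shuttle) gives the 2-substituted acrylate (Markovnikov alkoxycarbonylation of a terminal alkyne); the acid is buffered as the pyridinium salt, the trisubstituted olefins do not insert, and C2 is untouched.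

Step 9
Reactants: 12 methyl 2-[(2R)-5-homofarnesyl-3,6-dihydro-2H-pyran-2-yl]prop-2-enoate
Product: 13 2-[(2R)-5-homofarnesyl-3,6-dihydro-2H-pyran-2-yl]prop-2-enoic acid
Conditions: LiOH·H2O (3 equiv), THF/H2O (3:1), 0 °C → rt; then 1 M HCl to pH 3–4, 0 °C
Reagents that add atoms: lithium hydroxide, [Li+].[OH-]
Why: Hydroxide attacks the ester carbonyl (saponification) in preference to the β-carbon of the 2-substituted acrylate at low temperature; C2 has no hydrogen acidic enough to be removed, and cold, brief acidification spares the triene and the allylic ether.

## Compound list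

1 | 1,1-dimethoxypropan-2-one | CC(=O)C(OC)OC | starting material
2 | (2E,6E)-farnesyl bromide, (2E,6E)-1-bromo-3,7,11-trimethyldodeca-2,6,10-triene | BrC/C=C(\C)CC/C=C(\C)CCC=C(C)C | starting material
3 | lithium 3,3-dimethoxyprop-1-en-2-olate | [Li]OC(=C)C(OC)OC | intermediate (not isolated)
4 | (5E,9E)-1,1-dimethoxy-6,10,14-trimethylpentadeca-5,9,13-trien-2-one | COC(OC)C(=O)CC/C=C(\C)CC/C=C(\C)CCC=C(C)C | intermediate
5 | (6E,10E)-3-(dimethoxymethyl)-7,11,15-trimethylhexadeca-2,6,10,14-tetraene, mixture of (2E) and (2Z) | CC=C(CC/C=C(\C)CC/C=C(\C)CCC=C(C)C)C(OC)OC | intermediate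
6 | 2-[(3E,7E)-4,8,12-trimethyltrideca-3,7,11-trien-1-yl]but-2-enal, mixture of (2E) and (2Z) | CC=C(CC/C=C(\C)CC/C=C(\C)CCC=C(C)C)C=O | intermediate
7 | (1E)-1-(tert-butyldimethylsilyloxy)-2-[(3E,7E)-4,8,12-trimethyltrideca-3,7,11-trien-1-yl]buta-1,3-diene | C=C/C(CC/C=C(\C)CC/C=C(\C)CCC=C(C)C)=C/O[Si](C)(C)C(C)(C)C | intermediate
8 | 3-(trimethylsilyl)propynal | O=CC#C[Si](C)(C)C | starting material
9 | (2R,6R)-6-(tert-butyldimethylsilyloxy)-2-[(trimethylsilyl)ethynyl]-5-[(3E,7E)-4,8,12-trimethyltrideca-3,7,11-trien-1-yl]-3,6-dihydro-2H-pyran, 2,6-cis | C[Si](C)(C)C#C[C@H]1CC=C(CC/C=C(\C)CC/C=C(\C)CCC=C(C)C)[C@@H](O[Si](C)(C)C(C)(C)C)O1 | intermediate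
10 | (2R)-2-[(trimethylsilyl)ethynyl]-5-[(3E,7E)-4,8,12-trimethyltrideca-3,7,11-trien-1-yl]-3,6-dihydro-2H-pyran | C[Si](C)(C)C#C[C@H]1CC=C(CC/C=C(\C)CC/C=C(\C)CCC=C(C)C)CO1 | intermediate
11 | (2R)-2-ethynyl-5-[(3E,7E)-4,8,12-trimethyltrideca-3,7,11-trien-1-yl]-3,6-dihydro-2H-pyran | C#C[C@H]1CC=C(CC/C=C(\C)CC/C=C(\C)CCC=C(C)C)CO1 | intermediate
12 | methyl 2-[(2R)-5-[(3E,7E)-4,8,12-trimethyltrideca-3,7,11-trien-1-yl]-3,6-dihydro-2H-pyran-2-yl]prop-2-enoate | C=C(C(=O)OC)[C@H]1CC=C(CC/C=C(\C)CC/C=C(\C)CCC=C(C)C)CO1 | intermediate
13 | 2-[(2R)-5-[(3E,7E)-4,8,12-trimethyltrideca-3,7,11-trien-1-yl]-3,6-dihydro-2H-pyran-2-yl]prop-2-enoic acid | C=C(C(=O)O)[C@H]1CC=C(CC/C=C(\C)CC/C=C(\C)CCC=C(C)C)CO1 | target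

## Step count and least certain steps

Total step count: 9. Longest linear sequence: 9 steps (1 and 2 to 13); 8 enters at step 5 as a purchased component.

Step 5 (key step).
- What may go wrong: loss of periselectivity, that is a stepwise vinylogous Mukaiyama-type addition with silyl transfer to the aldehyde oxygen, or protodesilylation of the diene on the Lewis acid. Either would give open-chain material instead of the ring. Facial discrimination of a slim, linear alkynyl aldehyde may also be incomplete.
- Fallback: it sets out from 5. Ionisation of the acetal with TMSOTf and i-Pr2NEt in CH2Cl2 at −20 °C, followed by γ-deprotonation, should give (1E)-1-methoxy-2-homofarnesylbuta-1,3-diene F1, whose methyl group cannot migrate. Cycloaddition of F1 with 8 under (L)CrCl should give (2R,6S)-6-methoxy-2-[(trimethylsilyl)ethynyl]-5-homofarnesyl-3,6-dihydro-2H-pyran F2 (2,6-cis). Its methoxy group is removed with Et3SiH and BF3·OEt2 as in step 6, and the route is rejoined at 10.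

Step 6.
- What may go wrong: the allylic oxocarbenium ion may be captured at C4, or by the C3'=C4' olefin of the side chain (cation–olefin cyclisation), before hydride transfer to C6.
- Fallback: it avoids the cation and sets out from 9. TBAF buffered with AcOH in THF removes both silyl groups and should give the lactol (2R)-2-ethynyl-5-homofarnesyl-3,6-dihydro-2H-pyran-6-ol F3. NaBH4 with CeCl3·7H2O in MeOH at 0 °C reduces the open hydroxy-enal form to (3R,5Z,9E,13E)-6-(hydroxymethyl)-10,14,18-trimethylnonadeca-5,9,13,17-tetraen-1-yn-3-ol F4. NaH and N-tosylimidazole in THF sulfonylate the primary allylic oxygen to [(3R,5Z,9E,13E)-3-hydroxy-10,14,18-trimethylnonadeca-5,9,13,17-tetraen-1-yn-6-yl]methyl 4-methylbenzenesulfonate F5. The secondary alkoxide then closes the ring by SN2 displacement at C6 with the C2–O bond untouched, and the route is rejoined at 11.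

Step 8.
- What may go wrong: erosion of Markovnikov regioselectivity by the branched, oxygenated propargylic substituent, or slow turnover with acid-induced decay of the triene.
- Fallback: it sets out from 11. α-Selective hydrostannation of the propargylic ether with Bu3SnH and Mo(CO)3(CNtBu)3 in THF should give (2R)-2-[1-(tributylstannyl)ethenyl]-5-homofarnesyl-3,6-dihydro-2H-pyran F6. Iododestannylation with I2 in CH2Cl2 at 0 °C gives (2R)-2-(1-iodoethenyl)-5-homofarnesyl-3,6-dihydro-2H-pyran F7. Carbonylation of the alkenyl iodide with Pd(PPh3)4 (zerovalent palladium), CO, MeOH and Et3N in DMF returns to the route at 12.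

Step 1.
- What may go wrong: proton exchange between product and enolate leading to double alkylation, with some O-alkylation or enolisation toward the acetal carbon.
- Fallback: it sets out from 2. The doubly activated methylene of methyl 4,4-dimethoxy-3-oxobutanoate F8 is alkylated with 2 (K2CO3, acetone, reflux) to give methyl (4E,8E)-2-(2,2-dimethoxyacetyl)-5,9,13-trimethyltetradeca-4,8,12-trienoate F9. Krapcho dealkoxycarbonylation (LiCl, wet DMSO, 140 °C) returns to the route at 4.

Step 9.
- What may go wrong: conjugate addition of hydroxide to the acrylate followed by β-elimination of the ring oxygen, which would open the ring and put the configuration at C2 at risk.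
- Fallback: it sets out from 11. The carbonylation of step 8 is run with 2-(trimethylsilyl)ethanol in THF in place of methanol to give 2-(trimethylsilyl)ethyl 2-[(2R)-5-homofarnesyl-3,6-dihydro-2H-pyran-2-yl]prop-2-enoate F10. Fluoride-induced fragmentation (TBAF, THF, 0 °C) and mild acidification come back to the route at 13 without any hydroxide.

## Further compounds

F1 | step 5 | (1E)-1-methoxy-2-[(3E,7E)-4,8,12-trimethyltrideca-3,7,11-trien-1-yl]buta-1,3-diene | C=C/C(CC/C=C(\C)CC/C=C(\C)CCC=C(C)C)=C/OC
F2 | step 5 | (2R,6S)-6-methoxy-2-[(trimethylsilyl)ethynyl]-5-[(3E,7E)-4,8,12-trimethyltrideca-3,7,11-trien-1-yl]-3,6-dihydro-2H-pyran, 2,6-cis | C[Si](C)(C)C#C[C@H]1CC=C(CC/C=C(\C)CC/C=C(\C)CCC=C(C)C)[C@@H](OC)O1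
F3 | step 6 | (2R)-2-ethynyl-5-[(3E,7E)-4,8,12-trimethyltrideca-3,7,11-trien-1-yl]-3,6-dihydro-2H-pyran-6-ol, mixture of C6 epimers | C#C[C@H]1CC=C(CC/C=C(\C)CC/C=C(\C)CCC=C(C)C)C(O)O1
F4 | step 6 | (3R,5Z,9E,13E)-6-(hydroxymethyl)-10,14,18-trimethylnonadeca-5,9,13,17-tetraen-1-yn-3-ol | C#C[C@H](O)C/C=C(\CO)CC/C=C(\C)CC/C=C(\C)CCC=C(C)C
F5 | step 6 | [(3R,5Z,9E,13E)-3-hydroxy-10,14,18-trimethylnonadeca-5,9,13,17-tetraen-1-yn-6-yl]methyl 4-methylbenzenesulfonate | C#C[C@H](O)C/C=C(\COS(=O)(=O)c1ccc(C)cc1)CC/C=C(\C)CC/C=C(\C)CCC=C(C)C
F6 | step 8 | (2R)-2-[1-(tributylstannyl)ethenyl]-5-[(3E,7E)-4,8,12-trimethyltrideca-3,7,11-trien-1-yl]-3,6-dihydro-2H-pyran | C=C([Sn](CCCC)(CCCC)CCCC)[C@H]1CC=C(CC/C=C(\C)CC/C=C(\C)CCC=C(C)C)CO1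
F7 | step 8 | (2R)-2-(1-iodoethenyl)-5-[(3E,7E)-4,8,12-trimethyltrideca-3,7,11-trien-1-yl]-3,6-dihydro-2H-pyran | C=C(I)[C@H]1CC=C(CC/C=C(\C)CC/C=C(\C)CCC=C(C)C)CO1
F8 | step 1 | methyl 4,4-dimethoxy-3-oxobutanoate | COC(=O)CC(=O)C(OC)OC
F9 | step 1 | methyl (4E,8E)-2-(2,2-dimethoxyacetyl)-5,9,13-trimethyltetradeca-4,8,12-trienoate, racemic | COC(=O)C(C/C=C(\C)CC/C=C(\C)CCC=C(C)C)C(=O)C(OC)OC
F10 | step 9 | 2-(trimethylsilyl)ethyl 2-[(2R)-5-[(3E,7E)-4,8,12-trimethyltrideca-3,7,11-trien-1-yl]-3,6-dihydro-2H-pyran-2-yl]prop-2-enoate | C=C(C(=O)OCC[Si](C)(C)C)[C@H]1CC=C(CC/C=C(\C)CC/C=C(\C)CCC=C(C)C)CO1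
A1 | alternative 1 | (2R,4Z,8E,12E)-5-(hydroxymethyl)-1-[(4-methoxyphenyl)methoxy]-9,13,17-trimethyloctadeca-4,8,12,16-tetraen-2-ol | COc1ccc(COC[C@H](O)C/C=C(\CO)CC/C=C(\C)CC/C=C(\C)CCC=C(C)C)cc1
A2 | alternative 1 | [(3E,7E)-4,8,12-trimethyltrideca-3,7,11-trien-1-yl]magnesium bromide | Br[Mg]CC/C=C(\C)CC/C=C(\C)CCC=C(C)C
A3 | alternative 1 | prop-2-yn-1-ol | C#CCO
A4 | alternative 1 | (2R)-2-{[(4-methoxyphenyl)methoxy]methyl}oxirane | COc1ccc(COC[C@H]2CO2)cc1
A5 | alternative 1 | copper iodide, CuI | [Cu]I
A6 | alternative 2 | methyl 2-[(2R)-5-[(3E,7E)-4,8,12-trimethyltrideca-3,7,11-trien-1-yl]-3,6-dihydro-2H-pyran-2-yl]prop-2-enoate (identical with 12) | C=C(C(=O)OC)[C@H]1CC=C(CC/C=C(\C)CC/C=C(\C)CCC=C(C)C)CO1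
A7 | alternative 2 | methyl (5Z,9E,13E)-3-[(tert-butoxycarbonyl)oxy]-6-(hydroxymethyl)-10,14,18-trimethyl-2-methylidenenonadeca-5,9,13,17-tetraenoate, racemic | C=C(C(=O)OC)C(OC(=O)OC(C)(C)C)C/C=C(\CO)CC/C=C(\C)CC/C=C(\C)CCC=C(C)C
A8 | alternative 3 | tert-butyl({2-[(2R)-5-[(3E,7E)-4,8,12-trimethyltrideca-3,7,11-trien-1-yl]-3,6-dihydro-2H-pyran-2-yl]prop-2-en-1-yl}oxy)diphenylsilane | C=C(CO[Si](c1ccccc1)(c1ccccc1)C(C)(C)C)[C@H]1CC=C(CC/C=C(\C)CC/C=C(\C)CCC=C(C)C)CO1
A9 | alternative 3 | tert-butyl{[(3R,5Z,9E,13E)-3-(methoxymethoxy)-10,14,18-trimethyl-2-methylidene-6-(trimethylsilyl)nonadeca-5,9,13,17-tetraen-1-yl]oxy}diphenylsilane | C=C(CO[Si](c1ccccc1)(c1ccccc1)C(C)(C)C)[C@H](OCOC)C/C=C(\[Si](C)(C)C)CC/C=C(\C)CC/C=C(\C)CCC=C(C)C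
A10 | alternative 3 | tin tetrachloride, SnCl4 | Cl[Sn](Cl)(Cl)Cl
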